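**Target:** (2S,4R)-5,7-dimethoxy-8-(3-methylbut-2-en-1-yl)-2-phenylchroman-4-ol, i.e. the 2,4-trans flavan-4-ol (phenyl and OH on opposite faces).

**Assumptions:**
- The hydroboration (step 6) and oxidation (step 7) are telescoped but counted as two steps.
- (S)-DTBM-SEGPHOS is assumed to be the ligand antipode matched to the (S)-chromene, by analogy with L*CuH addition to β-substituted styrenes. If the first run consumes the (R)-chromene instead, the (R)-ligand is used.

## Retrosynthetic overview

1. Target 10: the C4–OH comes from stereoretentive oxidation of the C4–Bpin compound 9.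
2. 9 comes from racemic flav-3-ene 8 by a proposed CuH-catalysed Markovnikov hydroboration run as a kinetic resolution (creates C4, selects 2S).
3. The pyran ring of 8 (the only ring built; O1–C2 and C3–C4 bonds) comes from salicylaldehyde 6 and (E)-styrylboronic acid 7.
4. 6 comes from ortho-formylation of prenylphenol 5, which comes from aromatic Claisen rearrangement of ether 4, made from 3,5-dimethoxyphenol 1 and 3-chloro-3-methylbut-1-yne 2. Both aryl rings are purchased.

## Route

**Step 1**
Reactants: 1 (3,5-dimethoxyphenol); 2 (3-chloro-3-methylbut-1-yne)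
Product: 3, 1,3-dimethoxy-5-[(2-methylbut-3-yn-2-yl)oxy]benzene
Conditions: 2 (1.5 equiv), DBU, CuCl2·2H2O (1 mol%), MeCN, 0 °C → rt
Reagents that add atoms: none other than reactant 2 (3-chloro-3-methylbut-1-yne, CC(C)(Cl)C#C; Cl is lost)
Why: Cu-catalysed O-propargylation of a phenol with a tertiary propargylic chloride (copper acetylide-assisted ionisation) gives the hindered tertiary aryl ether; no stereocentre.

**Step 2**
Reactants: 3
Product: 4, 1,3-dimethoxy-5-[(2-methylbut-3-en-2-yl)oxy]benzene
Conditions: H2 (1 atm), Lindlar catalyst, quinoline, EtOAc, rt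
Reagents that add atoms: none
Why: Lindlar semi-hydrogenation stops the terminal alkyne at the alkene; rt avoids thermal cyclisation of the propargyl ether.

**Step 3**
Reactants: 4
Product: 5, 3,5-dimethoxy-2-(3-methylbut-2-en-1-yl)phenol
Conditions: PhNEt2, 130 °C
Reagents that add atoms: none
Why: Aromatic Claisen [3,3] rearrangement of the 1,1-dimethylallyl ether delivers a normal prenyl group to the ortho carbon (the two ortho positions are equivalent); the basic solvent suppresses acid-catalysed chroman formation.

**Step 4**
Reactants: 5
Product: 6, 2-hydroxy-4,6-dimethoxy-3-(3-methylbut-2-en-1-yl)benzaldehyde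
Conditions: MgCl2, Et3N, (CH2O)n, MeCN, reflux; aq. NH4Cl work-up
Reagents that add atoms: paraformaldehyde (formaldehyde, C=O)
Why: Magnesium phenoxide-directed ortho-formylation (Casnati–Skattebøl) goes to the only free ortho position and is non-acidic, so the o-prenylphenol survives.

**Step 5**
Reactants: 6; 7 ((E)-2-phenylvinylboronic acid)
Product: 8, racemic 5,7-dimethoxy-8-(3-methylbut-2-en-1-yl)-2-phenyl-2H-chromene
Conditions: 7 (1.3 equiv), Bn2NH (0.4 equiv), 4 Å MS, 1,4-dioxane, 90 °C
Reagents that add atoms: none other than reactant 7 ((E)-styrylboronic acid, OB(O)/C=C/c1ccccc1; only the styryl unit is retained)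
Why: Petasis borono-Mannich alkenyl transfer to the salicylaldehyde iminium, amine loss to the o-quinone methide and oxa-6π electrocyclisation close the pyran ring; C2 is formed racemic.

**Step 6**
Reactants: 8 (racemic)
Product: 9, 2-[(2S,4R)-5,7-dimethoxy-8-(3-methylbut-2-en-1-yl)-2-phenylchroman-4-yl]-4,4,5,5-tetramethyl-1,3,2-dioxaborolane (≤50% theoretical; the (R)-enantiomer of 8 is recovered)
Conditions: CuCl (5 mol%), NaOt-Bu (10 mol%), (S)-DTBM-SEGPHOS (5.5 mol%), HBpin (0.50 equiv), THF, 0 °C → rt, stopped at ≤50% conversion
Reagents that add atoms: pinacolborane, [H]B1OC(C)(C)C(C)(C)O1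
Why: Proposed new method: L*Cu–H adds syn across the C3=C4 vinylarene bond with Cu at benzylic C4 and H at C3, and stereoretentive σ-bond metathesis with HBpin then gives the C4–Bpin; for (S)-8 the ligand-preferred alkene face is the one anti to the C2 phenyl (matched), so boron ends up trans to phenyl (4R), whereas (R)-8 is mismatched and is left behind; the trisubstituted prenyl alkene does not insert into L*CuH; closest known reaction types are CuH-catalysed Markovnikov hydroboration of β-substituted vinylarenes and Cu–boryl kinetic resolution of 2-aryl-2H-chromenes (which places boron at C3, not C4).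

**Step 7**
Reactants: 9 (crude from step 6)
Product: 10, (2S,4R)-5,7-dimethoxy-8-(3-methylbut-2-en-1-yl)-2-phenylchroman-4-ol (target)
Conditions: 30% H2O2, 3 M NaOH, THF, 0 °C; Na2S2O3 quench; chromatography on Et3N-deactivated silica (separates recovered (R)-8)
Reagents that add atoms: hydrogen peroxide, OO
Why: Boronate oxidation by 1,2-migration of carbon from boron to oxygen proceeds with retention at C4; the basic, non-acidic conditions protect the very ionisable 5,7-dimethoxy benzylic alcohol and leave the prenyl alkene and C2 untouched.

## Compound list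

1 | 3,5-dimethoxyphenol | COc1cc(O)cc(OC)c1 | starting material
2 | 3-chloro-3-methylbut-1-yne | CC(C)(Cl)C#C | starting material
3 | 1,3-dimethoxy-5-[(2-methylbut-3-yn-2-yl)oxy]benzene | COc1cc(OC)cc(OC(C)(C)C#C)c1 | intermediate
4 | 1,3-dimethoxy-5-[(2-methylbut-3-en-2-yl)oxy]benzene | COc1cc(OC)cc(OC(C)(C)C=C)c1 | intermediate
5 | 3,5-dimethoxy-2-(3-methylbut-2-en-1-yl)phenol | COc1cc(O)c(CC=C(C)C)c(OC)c1 | intermediate
6 | 2-hydroxy-4,6-dimethoxy-3-(3-methylbut-2-en-1-yl)benzaldehyde | COc1cc(OC)c(C=O)c(O)c1CC=C(C)C | intermediate
7 | (E)-2-phenylvinylboronic acid | OB(O)/C=C/c1ccccc1 | starting material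
8 | rac-5,7-dimethoxy-8-(3-methylbut-2-en-1-yl)-2-phenyl-2H-chromene | COc1cc(OC)c2c(c1CC=C(C)C)OC(c1ccccc1)C=C2 | intermediate (racemic)
9 | 2-[(2S,4R)-5,7-dimethoxy-8-(3-methylbut-2-en-1-yl)-2-phenylchroman-4-yl]-4,4,5,5-tetramethyl-1,3,2-dioxaborolane | COc1cc(OC)c2c(c1CC=C(C)C)O[C@H](c1ccccc1)C[C@H]2B1OC(C)(C)C(C)(C)O1 | intermediate
10 | (2S,4R)-5,7-dimethoxy-8-(3-methylbut-2-en-1-yl)-2-phenylchroman-4-ol | COc1cc(OC)c2c(c1CC=C(C)C)O[C@H](c1ccccc1)C[C@H]2O | target

## Summary

Total steps: 7. Longest linear sequence: 7 (fully linear; 2 and 7 are purchased).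

Stereocentres: C2 is formed racemic in step 5 and resolved to S in step 6. C4 is set as R in step 6 and retained in step 7. Recovered (R)-8 could in principle be photoracemised through the ring-opened o-quinone methide and recycled; this is not counted in the route.

**Steps most likely to fail:**

1. **Step 6 (proposed new step).** Hydrocupration may be slow because the styrene is electron-rich and C4 sits next to the peri 5-OMe. The reverse regiochemistry (Cu at C3) would open the ring by β-aryloxide elimination. The selectivity factor may also be too low.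
   Fallback (known chemistry, flavanone approach): run the same propargylation/Lindlar/Claisen sequence on commercial 2'-hydroxy-4',6'-dimethoxyacetophenone, convert via the enaminone to 5,7-dimethoxy-8-prenylchromone, and set C2 by Pd(II)/pyridine-oxazoline-catalysed conjugate addition of PhB(OH)2 to give the (S)-flavanone. Reduce with NaBH4 to the 2,4-cis alcohol and invert C4 by Mitsunobu esterification and mild saponification.

2. **Step 5.** The aldehyde is electron-rich and doubly ortho-substituted, so iminium formation and alkenyl transfer may be sluggish.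
   Fallback: Claisen–Schmidt condensation of 6 with acetophenone to the (E)-enone, Luche reduction to the allylic alcohol, then mild cyclodehydration (cat. PPTS) through the o-quinone methide to rac-8.

3. **Step 3.** The tertiary allyl ether may fragment (loss of isoprene) or the product may cyclise to the 2,2-dimethylchroman at high temperature.
   Fallback: replace steps 1–3 by direct ortho-C-prenylation of the sodium phenoxide of 1 with prenyl bromide in toluene.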